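**The vessel.** You asked for a quick number on this vessel, in which E sits in the second phase and acts in the first as D, which turns X into G; here is my reckoning, with the problem as it stands.

- birch: X 0.071 M; E 0.12 M; run made earlier
- flask: X 0.071 M; E 0.0781 M; time 25 h; volume of the second phase over the first 1.0

birch run (percent of the X charged)

| time / h | G / % | X / % |
|---|---|---|
| 0.200 | 0 | 100.1 |
| 0.333 | 2.0 | 97.4 |
| 0.500 | 1.5 | 98.7 |
| 0.667 | 4.1 | 95.8 |
| 1.00 | 6.1 | 92.9 |
| 1.50 | 7.5 | 92.5 |
| 2.50 | 16.4 | 85.9 |

(scatter of a reading: 1 percentage point)

- in the second phase: E; everything else is in the first
- charges count per volume of the first phase; a concentration in a rate is the amount of a species over the volume of its own phase; every rate counts per litre of the first phase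
- what was read earlier has a scatter of 1 percentage point, one standard deviation
- steps that have been proposed: D + G -> Z; D <-> E; X + D -> G
- the earlier runs hold the two phases in the same ratio of volumes as the flask asked about

- how much G there is at 25 h, in percent of the X charged
- the change that raises the amount of G at 25 h, in percent of the X charged most ("none" if none brings more than 2 percentage points) (blue / green / none)
- amount of G at 25 h, in percent of the X charged, after green

- blue: doubling the amount of E, all else as stated
- green: doubling the transfer coefficient of E, all else as stated

**The feed.** X is charged in the smaller amount, so it is the limiting reagent, and its balance needs to know how much E has come across. I assume transfer is the rate-limiting step and treat E as a tank draining with one time constant. The birch reading of 16.4 % G at 2.50 h, with its scatter, gives the feed time constant τ, the E charge times the time over the G made: 25.8 h. The delivered share S is then the E charge over the X charge, times one minus exp(−t/τ). For this flask at 25 h, S is 68.3 %, and I expect G somewhat below that.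

**The choice.** Green takes τ to 12.9 h and brings S to 94.2 %, still under the X charged. Blue brings S to 137 %, past the X charged, and the proposed outlet for surplus D is D + G → Z. So I pick green. The forecast says 56 %, blue as the best change and 70 % after green, holding that “Doubling E helps in both cases”; we part on the choice.

**The result.** The simulation gives 64.4 % and names green, which gains 12 percentage points and reaches 76.9 %, while blue gains 3 points.

    D + G → Z (k = 4.70 /M/h)
    D ⇌ E, rate k2*([D] - [E]/K2) per volume of the first phase (partition coefficient = 1.50, kL = 0.0680 /h)
    X + D → G (k = 54.0 /M/h)

**The neighbour.** At 25 h this flask has used 68.3 % of its X, against S of 68.3 %, and holds 64.4 % as G and 3.92 % as Z. The neighbour flask is the same charge stopped at 15 h. The same τ of 25.8 h gives it S of 48.5 %. That neighbour flask has used 50.5 % of its X and holds 48.8 % as G.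

The data were computed for substances that don't exist.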